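**Retrosynthetic overview**
- Target ⇐ acetylation, acid-driven γ-lactonisation, exhaustive hydride reduction and ketone methylenation of a 5-menthyloxy γ-lactone adduct; its two oxidised ring carbons become the two CH2O groups.
- Key disconnection at the quaternary carbon: the β-carbon of the cycloheptanone reacts as a tertiary 3-oxoalkyl radical (a homoenolate equivalent, unmasked from a β,γ-enone by H-atom transfer) with the β-carbon of a butenolide. Two acceptor-type carbons are joined (1,6-dicarbonyl), setting the quaternary centre and both side-chain stereocentres in one step.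
- cis-Hydroazulenone ⇐ Pd-mediated silyl enol ether/alkene cyclisation ⇐ Cu-catalysed asymmetric conjugate addition with enolate silylation on 4,4-dimethylcyclohept-2-enone ⇐ diazoacetate ring expansion of 4,4-dimethylcyclohex-2-enone.
- Butenolide partner ⇐ furfural, (+)-menthol (traceless acetal controller) and tert-butyl bromoacetate.
- Ring order: seven-membered carbocycle, then cyclopentane, then the auxiliary lactone (reopened), and the γ-butyrolactone last.

Assumption: the SMILES is read as (2R)-2-[(3R)-5-oxooxolan-3-yl]-2-[(1R,3aR,8aS)-1,4,4-trimethyl-8-methylidenedecahydroazulen-1-yl]ethyl acetate; "C-q" is the methyl-bearing quaternary ring carbon and "(+)-menthyloxy" is [(1S,2R,5S)-5-methyl-2-(propan-2-yl)cyclohexyl]oxy.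

**Step 1**
Reactants: 1 4,4-dimethylcyclohex-2-en-1-one; 2 ethyl diazoacetate
Product: 3 ethyl 5,5-dimethyl-2-oxocyclohept-3-ene-1-carboxylate
Conditions: BF3·OEt2 (1.1 equiv), CH2Cl2, 0 °C → rt
Reagents that add atoms: none
Why: Lewis-acid-promoted diazoacetate homologation (Tiffeneau–Demjanov-type ring expansion), in which the saturated α′-carbon migrates in preference to the vinylic one, so the enone stays conjugated and the CMe2 group ends at C4 of the cycloheptenone; the ester-bearing centre is enolised and removed in step 2.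

**Step 2**
Reactants: 3 ethyl 5,5-dimethyl-2-oxocyclohept-3-ene-1-carboxylate
Product: 4 4,4-dimethylcyclohept-2-en-1-one
Conditions: LiCl, H2O (2 equiv), DMSO, 150 °C
Reagents that add atoms: none
Why: Krapcho dealkoxycarbonylation of the β-keto ester under neutral conditions that leave the enone untouched; no stereocentre is involved.

**Step 3**
Reactants: 4 4,4-dimethylcyclohept-2-en-1-one; 5 but-3-en-1-ylmagnesium bromide
Product: 8 trimethyl{[(3R)-3-(but-3-en-1-yl)-4,4-dimethylcyclohept-1-en-1-yl]oxy}silane, via di(but-3-enyl)zinc 6 (not isolated), via zinc enolate 7 (not isolated)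
Conditions: 5, ZnCl2 (0.5 equiv per 5), Et2O, 0 °C → rt, 1,4-dioxane, filter; Cu(OTf)2 (2 mol %), (S,R,R)-phosphoramidite [O,O′-(S)-1,1′-binaphthyl-2,2′-diyl N,N-bis((R)-1-phenylethyl)phosphoramidite] (4 mol %), toluene, −30 °C, 4; then TMSOTf (1.5 equiv), −30 → 0 °C; non-aqueous work-up
Reagents that add atoms: trimethylsilyl trifluoromethanesulfonate, C[Si](C)(C)OS(=O)(=O)C(F)(F)F; zinc dichloride, Cl[Zn]Cl (its zinc stays only in 6 and 7)
Why: copper-catalysed asymmetric conjugate addition of a dialkylzinc followed by O-silylation of the zinc enolate, which fixes the enol ether at C1–C2; the (S,R,R)-ligand delivers the alkyl group to the same enone face as in its (S)-3-alkylcycloalkanone-forming additions, which here is 3R because the CMe2 carbon outranks C2.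

**Step 4**
Reactants: 8 trimethyl{[(3R)-3-(but-3-en-1-yl)-4,4-dimethylcyclohept-1-en-1-yl]oxy}silane
Product: 9 (3aR,8aR)-8,8-dimethyl-3-methylideneoctahydroazulen-4(1H)-one
Conditions: Pd(OAc)2 (10 mol %), O2 (1 atm), DMSO, 45 °C
Reagents that add atoms: none
Why: palladium diacetate-mediated oxidative cyclisation of a silyl enol ether onto a pendant alkene (Kende-type cycloalkenylation, catalytic under O2), with 5-exo attack of the enol carbon and β-hydride elimination to the exocyclic methylene; the new bond must form on the face that carries the tether, so the ring fusion is cis (3aR).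

**Step 5**
Reactants: 10 furfural
Product: 11 5-hydroxyfuran-2(5H)-one
Conditions: O2, hν (visible), methylene blue (cat.), MeOH, 20 °C
Reagents that add atoms: dioxygen, O=O
Why: dye-sensitised photooxygenation, in which singlet oxygen adds [4+2] to the furan and methanolysis of the endoperoxide expels the formyl carbon as methyl formate; C5 is a racemic, epimerisable hemiacetal.

**Step 6**
Reactants: 11 5-hydroxyfuran-2(5H)-one; 12 (+)-menthol
Product: 13 (5S)-5-[(+)-menthyloxy]furan-2(5H)-one
Conditions: neat, 100 °C, reduced pressure (−H2O); crystallise from hexanes; mother liquor re-equilibrated with cat. TsOH and recrystallised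
Reagents that add atoms: none
Why: acetalisation of the pseudo-acid with the chiral alcohol; the C5 epimers interconvert under acid and the (5S)-(+)-menthyl diastereomer crystallises out (crystallisation-induced diastereomer enrichment), fixing the acetal centre that later controls the radical addition.

**Step 7**
Reactants: 13 (5S)-5-[(+)-menthyloxy]furan-2(5H)-one
Product: 14 (5S)-3-iodo-5-[(+)-menthyloxy]furan-2(5H)-one
Conditions: I2 (1.5 equiv), pyridine/CH2Cl2 1:1, 0 °C → rt
Reagents that add atoms: diiodine, II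
Why: α-iodination of the unsaturated lactone by the pyridine addition–iodination–elimination sequence (Johnson-type α-iodination); the acetal centre is not involved.

**Step 8**
Reactants: 14 (5S)-3-iodo-5-[(+)-menthyloxy]furan-2(5H)-one; 15 tert-butyl bromoacetate
Product: 17 tert-butyl 2-[(5S)-5-[(+)-menthyloxy]-2-oxo-2,5-dihydrofuran-3-yl]acetate, via Reformatsky reagent 16 (not isolated)
Conditions: 15, Zn dust (TMSCl-activated), THF, rt; then 14, Pd2(dba)3 (2.5 mol %), XPhos (10 mol %), THF, rt → 45 °C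
Reagents that add atoms: zinc, [Zn] (stays only in 16)
Why: zinc insertion gives the Reformatsky reagent, which undergoes Negishi cross-coupling with the α-iodo-enoate under zerovalent palladium faster than the weakly nucleophilic zinc enolate can add conjugately; no new stereocentre is formed.

**Step 9 (key step)**
Reactants: 9 (3aR,8aR)-8,8-dimethyl-3-methylideneoctahydroazulen-4(1H)-one; 17 tert-butyl 2-[(5S)-5-[(+)-menthyloxy]-2-oxo-2,5-dihydrofuran-3-yl]acetate
Product: 18 tert-butyl 2-[(3R,4R,5S)-5-[(+)-menthyloxy]-2-oxo-4-[(1S,3aR,8aR)-1,4,4-trimethyl-8-oxodecahydroazulen-1-yl]oxolan-3-yl]acetate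
Conditions: 9 (1 equiv), 17 (2 equiv), Fe(acac)3 (30 mol %), PhSiH2(Oi-Pr) (2.5 equiv), THF with i-PrOH (5 equiv), degassed, 40 °C
Reagents that add atoms: none
Why: metal-hydride H-atom transfer (Mukaiyama-type reductive olefin coupling, Giese addition) converts the exocyclic alkene of the β,γ-enone into the tertiary 3-oxoalkyl radical at C-q, which is a ketone homoenolate equivalent, and this adds to C4 of the butenolide so that two β-acceptor carbons are joined; the radical reacts on the convex face of the cis-fused bicycle (new bond syn to the ring-fusion hydrogens), the butenolide is attacked anti to the C5 menthyloxy group, and the resulting lactone enolate is protonated anti to the new bulky group (C3 cis to C4).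

**Step 10**
Reactants: 18 tert-butyl 2-[(3R,4R,5S)-5-[(+)-menthyloxy]-2-oxo-4-[(1S,3aR,8aR)-1,4,4-trimethyl-8-oxodecahydroazulen-1-yl]oxolan-3-yl]acetate
Product: 19 tert-butyl 2-[(3R,4R,5S)-5-[(+)-menthyloxy]-2-oxo-4-[(1R,3aR,8aS)-1,4,4-trimethyl-8-methylidenedecahydroazulen-1-yl]oxolan-3-yl]acetate
Conditions: Zn, CH2Br2, TiCl4 (pre-aged in THF, 5 °C), CH2Cl2, 0 °C → rt
Reagents that add atoms: dibromomethane, BrCBr
Why: Takai–Lombardo methylenation is non-basic, so the epimerisable C3 lactone centre and the ring-fusion α-centre survive, and it is selective for the ketone over the lactone, acetal and tert-butyl ester; only the descriptors change, not the configurations.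

**Step 11**
Reactants: 19 tert-butyl 2-[(3R,4R,5S)-5-[(+)-menthyloxy]-2-oxo-4-[(1R,3aR,8aS)-1,4,4-trimethyl-8-methylidenedecahydroazulen-1-yl]oxolan-3-yl]acetate
Product: 20 tert-butyl (3R,4R)-5-hydroxy-3-(hydroxymethyl)-4-[(1R,3aR,8aS)-1,4,4-trimethyl-8-methylidenedecahydroazulen-1-yl]pentanoate
Conditions: LiBH4 (3 equiv), THF, 0 °C → rt; AcOH quench
Reagents that add atoms: none
Why: exhaustive borohydride reduction of the γ-alkoxy lactone (pseudo-ester) opens the ring, releases the masked aldehyde with loss of menthol and takes both carbons to primary alcohols, while the tert-butyl ester and the 1,1-disubstituted alkene are inert; no stereocentre is touched.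

**Step 12**
Reactants: 20 tert-butyl (3R,4R)-5-hydroxy-3-(hydroxymethyl)-4-[(1R,3aR,8aS)-1,4,4-trimethyl-8-methylidenedecahydroazulen-1-yl]pentanoate
Product: 21 (4R)-4-{(1R)-2-hydroxy-1-[(1R,3aR,8aS)-1,4,4-trimethyl-8-methylidenedecahydroazulen-1-yl]ethyl}oxolan-2-one
Conditions: TFA/CH2Cl2 1:5, 0 °C, 1 h; aq NaHCO3
Reagents that add atoms: none
Why: acidolysis of the tert-butyl ester and lactonisation, in which the hydroxymethyl on C3 closes the γ-lactone (5-exo, favoured kinetically and thermodynamically over the δ-lactone from the hindered neopentyl-type CH2OH); stereocentres are untouched.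

**Step 13**
Reactants: 21 (4R)-4-{(1R)-2-hydroxy-1-[(1R,3aR,8aS)-1,4,4-trimethyl-8-methylidenedecahydroazulen-1-yl]ethyl}oxolan-2-one
Product: 22 (2R)-2-[(3R)-5-oxooxolan-3-yl]-2-[(1R,3aR,8aS)-1,4,4-trimethyl-8-methylidenedecahydroazulen-1-yl]ethyl acetate
Conditions: Ac2O, pyridine, DMAP (cat.), CH2Cl2, rt
Reagents that add atoms: acetic anhydride, CC(=O)OC(C)=O
Why: DMAP-catalysed acylation of the one remaining primary alcohol gives the target without touching any stereocentre.

**Compound list**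
1 | 4,4-dimethylcyclohex-2-en-1-one | CC1(C)CCC(=O)C=C1 | starting material
2 | ethyl diazoacetate | CCOC(=O)C=[N+]=[N-] | starting material
3 | ethyl 5,5-dimethyl-2-oxocyclohept-3-ene-1-carboxylate (racemic at C1) | CCOC(=O)C1CCC(C)(C)C=CC1=O | intermediate
4 | 4,4-dimethylcyclohept-2-en-1-one | CC1(C)CCCC(=O)C=C1 | intermediate
5 | but-3-en-1-ylmagnesium bromide | C=CCC[Mg]Br | starting material
6 | di(but-3-en-1-yl)zinc | C=CCC[Zn]CCC=C | intermediate (not isolated)
7 | (but-3-en-1-yl)zinc (3R)-3-(but-3-en-1-yl)-4,4-dimethylcyclohept-1-en-1-olate | C=CCC[Zn]OC1=C[C@@H](CCC=C)C(C)(C)CCC1 | intermediate (not isolated)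
8 | trimethyl{[(3R)-3-(but-3-en-1-yl)-4,4-dimethylcyclohept-1-en-1-yl]oxy}silane | C[Si](C)(C)OC1=C[C@@H](CCC=C)C(C)(C)CCC1 | intermediate
9 | (3aR,8aR)-8,8-dimethyl-3-methylideneoctahydroazulen-4(1H)-one (cis-fused) | O=C1CCCC(C)(C)[C@@H]2CCC(=C)[C@H]12 | intermediate
10 | furfural | O=Cc1ccco1 | starting material
11 | 5-hydroxyfuran-2(5H)-one (racemic) | O=C1C=CC(O)O1 | intermediate
12 | (+)-menthol, (1S,2R,5S)-5-methyl-2-(propan-2-yl)cyclohexan-1-ol | O[C@H]1C[C@@H](C)CC[C@@H]1C(C)C | starting material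
13 | (5S)-5-[(+)-menthyloxy]furan-2(5H)-one | O=C1C=C[C@@H](O[C@H]2C[C@@H](C)CC[C@@H]2C(C)C)O1 | intermediate
14 | (5S)-3-iodo-5-[(+)-menthyloxy]furan-2(5H)-one | O=C1C(I)=C[C@@H](O[C@H]2C[C@@H](C)CC[C@@H]2C(C)C)O1 | intermediate
15 | tert-butyl bromoacetate | CC(C)(C)OC(=O)CBr | starting material
16 | (2-tert-butoxy-2-oxoethyl)zinc bromide | CC(C)(C)OC(=O)C[Zn]Br | intermediate (not isolated)
17 | tert-butyl 2-[(5S)-5-[(+)-menthyloxy]-2-oxo-2,5-dihydrofuran-3-yl]acetate | O=C1C(CC(=O)OC(C)(C)C)=C[C@@H](O[C@H]2C[C@@H](C)CC[C@@H]2C(C)C)O1 | intermediate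
18 | tert-butyl 2-[(3R,4R,5S)-5-[(+)-menthyloxy]-2-oxo-4-[(1S,3aR,8aR)-1,4,4-trimethyl-8-oxodecahydroazulen-1-yl]oxolan-3-yl]acetate | O=C1CCCC(C)(C)[C@@H]2CC[C@@](C)([C@H]([C@@H](O[C@H]4C[C@@H](C)CC[C@@H]4C(C)C)OC3=O)[C@H]3CC(=O)OC(C)(C)C)[C@H]12 | intermediate
19 | tert-butyl 2-[(3R,4R,5S)-5-[(+)-menthyloxy]-2-oxo-4-[(1R,3aR,8aS)-1,4,4-trimethyl-8-methylidenedecahydroazulen-1-yl]oxolan-3-yl]acetate | C=C1CCCC(C)(C)[C@@H]2CC[C@@](C)([C@H]([C@@H](O[C@H]4C[C@@H](C)CC[C@@H]4C(C)C)OC3=O)[C@H]3CC(=O)OC(C)(C)C)[C@H]12 | intermediate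
20 | tert-butyl (3R,4R)-5-hydroxy-3-(hydroxymethyl)-4-[(1R,3aR,8aS)-1,4,4-trimethyl-8-methylidenedecahydroazulen-1-yl]pentanoate | C=C1CCCC(C)(C)[C@@H]2CC[C@@](C)([C@H](CO)[C@H](CO)CC(=O)OC(C)(C)C)[C@H]12 | intermediate
21 | (4R)-4-{(1R)-2-hydroxy-1-[(1R,3aR,8aS)-1,4,4-trimethyl-8-methylidenedecahydroazulen-1-yl]ethyl}oxolan-2-one | C=C1CCCC(C)(C)[C@@H]2CC[C@@](C)([C@H](CO)[C@@H]3COC(=O)C3)[C@H]12 | intermediate
22 | (2R)-2-[(3R)-5-oxooxolan-3-yl]-2-[(1R,3aR,8aS)-1,4,4-trimethyl-8-methylidenedecahydroazulen-1-yl]ethyl acetate | C=C1CCCC(C)(C)[C@@H]2CC[C@@](C)([C@H](COC(C)=O)[C@@H]3COC(=O)C3)[C@H]12 | target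

**Step count and risks**
Total steps: 13. Longest linear sequence: 9 steps (steps 1–4 and 9–13); steps 5–8 build the butenolide partner.

The three steps most likely to fail:

Step 9 (iron-hydride coupling). The tertiary radical can give back a hydrogen atom to form the conjugated tetrasubstituted enone, the acceptor can be reduced, and the cis C3 centre can epimerise. Fallback, from compound 9 back to compound 18: the radical is made by C–O fragmentation instead of H-atom transfer to the alkene. Mukaiyama hydration of 9 (Mn(dpm)3 cat., PhSiH3, O2, i-PrOH, 0 °C, then PPh3), where O2 capture outruns isomerisation, gives (3R,3aR,8aR)-3-hydroxy-3,8,8-trimethyloctahydroazulen-4(1H)-one F1 (the carbinol configuration is irrelevant). Acylation with N-phthalimidoyl chlorooxalate (Et3N, DMAP, CH2Cl2, −20 °C) gives (3R,3aR,8aR)-3,8,8-trimethyl-4-oxodecahydroazulen-3-yl 1,3-dioxoisoindolin-2-yl oxalate F2. Blue-LED irradiation of F2 with Ru(bpy)3(PF6)2 (cat.), Hantzsch ester and i-Pr2NEt·HBF4 in the presence of 17 fragments it to the same tertiary radical, which adds to 17 with the same facial preferences and returns to 18.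

Step 4 (Pd cyclisation). Saegusa-type dehydrosilylation or Pd–H isomerisation of the β,γ-enone into conjugation can compete. Fallback, from compound 4 back to compound 9: the ring is closed on an alkyne with gold. Compound 4 is taken through the step-3 protocol with bis[4-(trimethylsilyl)but-3-yn-1-yl]zinc to give [4-(trimethylsilyl)but-3-yn-1-yl]zinc (3R)-4,4-dimethyl-3-[4-(trimethylsilyl)but-3-yn-1-yl]cyclohept-1-en-1-olate F3, which is trapped with TBSOTf as tert-butyl(dimethyl){[(3R)-4,4-dimethyl-3-[4-(trimethylsilyl)but-3-yn-1-yl]cyclohept-1-en-1-yl]oxy}silane F4. K2CO3/MeOH removes the alkynyl silane to give {[(3R)-3-(but-3-yn-1-yl)-4,4-dimethylcyclohept-1-en-1-yl]oxy}(tert-butyl)dimethylsilane F5. Ph3PAuNTf2 (2 mol %) in CH2Cl2/MeOH 10:1 at rt then effects 5-exo-dig carbocyclisation with protodeauration, giving 9 without any palladium hydride.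

Step 8 (Negishi coupling). The zinc enolate may add conjugately to the iodobutenolide or the coupling may stall. Fallback, from compound 13 back to compound 17: the acetate arm is put in by conjugate addition, alkylation and elimination. PhSH with Et3N (cat.) adds to 13 anti to the menthyloxy group to give (4S,5S)-5-[(+)-menthyloxy]-4-(phenylsulfanyl)oxolan-2-one F6. LDA (THF, −78 °C) forms its lithium enolate F7, and 15 alkylates it trans to sulfur to give tert-butyl 2-[(3R,4S,5S)-5-[(+)-menthyloxy]-2-oxo-4-(phenylsulfanyl)oxolan-3-yl]acetate F8. mCPBA (1 equiv, −78 °C) gives the corresponding sulfoxide F9 (mixture at sulfur), and its thermal syn-elimination (toluene, 80 °C, CaCO3) toward the acidic C3–H, which is cis to sulfur, returns 17.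

**Further compounds**
F1 | step 9 | (3R,3aR,8aR)-3-hydroxy-3,8,8-trimethyloctahydroazulen-4(1H)-one | O=C1CCCC(C)(C)[C@@H]2CC[C@@](C)(O)[C@H]12
F2 | step 9 | (3R,3aR,8aR)-3,8,8-trimethyl-4-oxodecahydroazulen-3-yl 1,3-dioxoisoindolin-2-yl oxalate | O=C1CCCC(C)(C)[C@@H]2CC[C@@](C)(OC(=O)C(=O)ON3C(=O)c4ccccc4C3=O)[C@H]12
F3 | step 4 | [4-(trimethylsilyl)but-3-yn-1-yl]zinc (3R)-4,4-dimethyl-3-[4-(trimethylsilyl)but-3-yn-1-yl]cyclohept-1-en-1-olate | C[Si](C)(C)C#CCC[Zn]OC1=C[C@@H](CCC#C[Si](C)(C)C)C(C)(C)CCC1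
F4 | step 4 | tert-butyl(dimethyl){[(3R)-4,4-dimethyl-3-[4-(trimethylsilyl)but-3-yn-1-yl]cyclohept-1-en-1-yl]oxy}silane | CC(C)(C)[Si](C)(C)OC1=C[C@@H](CCC#C[Si](C)(C)C)C(C)(C)CCC1
F5 | step 4 | {[(3R)-3-(but-3-yn-1-yl)-4,4-dimethylcyclohept-1-en-1-yl]oxy}(tert-butyl)dimethylsilane | CC(C)(C)[Si](C)(C)OC1=C[C@@H](CCC#C)C(C)(C)CCC1
F6 | step 8 | (4S,5S)-5-[(+)-menthyloxy]-4-(phenylsulfanyl)oxolan-2-one | O=C1C[C@H](Sc2ccccc2)[C@@H](O[C@H]3C[C@@H](C)CC[C@@H]3C(C)C)O1
F7 | step 8 | lithium (4S,5S)-5-[(+)-menthyloxy]-4-(phenylsulfanyl)-4,5-dihydrofuran-2-olate | [Li]OC1=C[C@H](Sc2ccccc2)[C@@H](O[C@H]3C[C@@H](C)CC[C@@H]3C(C)C)O1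
F8 | step 8 | tert-butyl 2-[(3R,4S,5S)-5-[(+)-menthyloxy]-2-oxo-4-(phenylsulfanyl)oxolan-3-yl]acetate | O=C1[C@@H](CC(=O)OC(C)(C)C)[C@H](Sc2ccccc2)[C@@H](O[C@H]3C[C@@H](C)CC[C@@H]3C(C)C)O1
F9 | step 8 | S-oxide of F8, tert-butyl 2-[5-[(+)-menthyloxy]-2-oxo-4-(phenylsulfinyl)oxolan-3-yl]acetate (ring configuration as F8, mixture at sulfur) | O=C1[C@@H](CC(=O)OC(C)(C)C)[C@H](S(=O)c2ccccc2)[C@@H](O[C@H]3C[C@@H](C)CC[C@@H]3C(C)C)O1
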